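## The problem

Numbering used throughout: the 14-membered ring is C1 (ring-fusion CH), C2 (lactone OCH), C3=C4, C5, C6, C7=C8, C9 (CHOAc), C10, C11=C12, C13, C14; the lactone carbons are C15 (alpha), C16 (carbonyl) and C17 (exo-methylene).

The target is a cembrane-type carbocycle with three E-trisubstituted alkenes, trans-fused at C1/C2 to an alpha-methylene-gamma-butyrolactone, and it carries an allylic acetate at C9. Closing a 14-membered ring without disturbing these alkenes is the main problem, since olefin-forming ring closures at trisubstituted positions give poor geometric control. There are three stereocentres: C1 and C2 are neighbours, so one can control the other, whereas C9 is seven bonds from C2 and must be set by a reagent. The methylene lactone is a Michael and radical acceptor and does not tolerate base or nucleophiles. C2 is doubly allylic and becomes epimerisable once a butenolide is present. The C9 acetate would not survive the ester cleavages needed elsewhere. The enabling feature is that C1 is the lactone beta-carbon, carries C14, and lies next to C15 with its exocyclic C17. This is the pattern produced when a C14 radical adds to C1 of a C1=C15 butenolide bearing a leaving group on C17, so ring closure, the C1 stereocentre and the methylene group can arise in one event.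

## Retrosynthesis

**C9 acetate.** The C9–O acyl bond of target 26 is cut first, giving alcohol 25 and its TBS ether 24. An acetate cannot be carried through the methanolysis and saponification used earlier, while a silyl ether can. The forward reaction needs a desilylation that spares the methylene lactone, so a buffered acidic fluoride source is required.

**Ring closure (key cut).** In 24 the C1–C14 bond is cut and C15=C17 is traded for C1=C15 plus a C17–SO2Ph bond, leading to the acyclic redox-active ester 23.
- Cuts at the trisubstituted alkenes would need E-selective ring-closing olefinations.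
- Cuts at C8–C9 or C9–C10 would create the remote C9 centre during macrocyclisation without a neighbouring control element.
- The chosen cut removes the ring, the C1 stereocentre and the exo-methylene at once and leaves a chain with two independent stereocentres.
- The forward reaction needs a nucleophilic primary C14 radical generated under neutral conditions, addition anti to the C2 substituent, and loss of sulfonyl faster than any reverse or reductive pathway.

**Butenolide.** In 23 the C1=C15 alkene is cut by ring-closing metathesis to diene 22, and the ester C–O bond of 22 leads to doubly allylic alcohol 18 and acid 21. Acid 21 comes from 2-(bromomethyl)acrylic acid 19 and sodium benzenesulfinate 20.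
- A Barbier allylation with a 2-(bromomethyl)acrylate would give the methylene lactone directly, which is the wrong acceptor.
- Metallated sulfonylmethyl acrylates are not readily available.
- The forward reaction needs the ruthenium carbene to load on the only monosubstituted alkene and close onto the acrylate.

**Redox-active ester.** The N-acyloxyphthalimide of 18 is cut to acid 16 and N-hydroxyphthalimide 17, and 16 comes from methyl ester 15. The ester is hydrolysed and activated before the butenolide exists, because no hydroxide can be used afterwards. The cost is that the activated ester must pass through an acylation and a metathesis.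

**C2 stereocentre.** The C1–C2 bond of 15 is cut to a vinyl nucleophile and enal 14, which comes from allylic alcohol 13 and acetate 12. C9 is too remote to help, so the vinyl transfer must be catalyst-controlled. The precursor is a plain geranial-type enal.

**C11=C12 alkene.** In 12 the C13–C14 bond is cut with allylic transposition (Johnson–Claisen) to allylic alcohol 9 and trimethyl orthoacetate 10, and 9 comes from enone 8. A Wittig-type construction of this trisubstituted alkene would be less selective. The rearrangement also delivers the ester whose carbonyl carbon is later lost as CO2. The configuration of the C11 carbinol is irrelevant.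

**C9 stereocentre and the C2–C9 chain.** The C9–C10 bond of 8 (via aldol 7) is cut to 3-methylbut-3-en-2-one 4 and enal 3. Enal 3 is made by allylic oxidation of geranyl acetate 1, which supplies C2–C9 with both E-alkenes in place. The forward aldol must set C9 by reagent control.

## Roads not taken

Alternative 1: The cut is C11=C12, made while the C9 oxygen and C12 are tied through a dimethylsilyl unit. The 14-membered cyclic silyl ether A1 (allyl group on C9, 1-silylvinyl group at C12) would undergo ring-closing metathesis with Mo(=CHCMe2Ph)(=NC6H3iPr2)(OCMe(CF3)2)2 to the strapped carbocycle A2.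
- Merits: the new alkene lies in a six-membered oxasilacycle, so its geometry is fixed; the entropic cost of macrocyclisation is paid in an easy Si–O bond formation; the metathesis is established chemistry.
- Weak points: the 1,1-disubstituted vinylsilane needs the sensitive molybdenum alkylidene. Silicon on C12 must then be exchanged for methyl with retention (halodesilylation and cross-coupling) in the presence of two other electron-rich trisubstituted alkenes. The C1/C2 pair must be built in the open chain. The methylene group must be added to the lactone by enolate chemistry at the end.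
- Comparison: this road controls the C11=C12 geometry better than the chosen plan, where that alkene passes through a homoallylic radical. The chosen plan offers instead a ring closure that also sets C1 and the methylene group, and only two steps after cyclisation.

Alternative 2: The cut is C3–C4 at the alkyne oxidation level. The seco diyne A3 would undergo ring-closing alkyne metathesis with Mo(≡CC6H4OMe)(OSiPh3)3 to the cycloalkynol A4. Hydroxyl-directed trans-hydroalumination (NaAlH2(OCH2CH2OMe)2), iodination and methyl cross-coupling would then build the E-C3=C4 alkene.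
- Merits: alkyne metathesis is probably the most dependable way to close a 14-membered ring and cannot scramble alkene geometry. In reliability of the ring-closing event this road is better than the chosen plan.
- Weak points: the free propargylic C2 hydroxyl sits next to the reacting alkyne. The C4 methyl group, the lactone and the methylene group are all installed after ring closure (hydrometalation, iodination, methylation, ether cleavage, oxidation and lactonisation). The C1/C2 pair must be set beforehand in the open chain.
- Comparison: the chosen plan accepts a riskier closure in exchange for a much shorter endgame and for using C2 to set C1 during cyclisation.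

Alternative 3: The cut is C8–C9. The seco ynal A5 would be cyclised at high dilution with Ni(cod)2, an N-heterocyclic carbene ligand and Et3SiH to the macrocyclic silyl ether A6.
- Merits: one step forms the C8–C9 bond, the C9 carbinol and the E-C7=C8 alkene. It is more convergent than the chosen plan and equally economical in creating a stereocentre during closure.
- Weak points: the alkyne carries methyl and methylene substituents of similar size, so endocyclic regiochemistry depends entirely on the ligand. C9 has no neighbouring stereocentre, so its configuration rests on a remote relay or a chiral ligand. The beta,gamma-unsaturated aldehyde of A5 is prone to conjugation. The methylene group must be added later with base.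
- Comparison: in the chosen plan the centre formed in the ring closure (C1) lies next to C2, and C9 is set early by a reagent of known sense.

Key step: step 14

Assumption (remark on the chemistry): the facial sense of the Ipc2BCl aldol (step 2) and of the amino-alcohol-catalysed vinyl transfer (step 8) is assigned by analogy with the closest known cases. Both reagent antipodes are available, so the configurations of 7 and 15 would be checked by Mosher ester analysis and the antipode exchanged if needed.

Step 1
Reactants: 1 geranyl acetate
Product: 3 (2E,6E)-3,7-dimethyl-8-oxoocta-2,6-dien-1-yl acetate, via 8-hydroxygeranyl acetate 2 (not isolated)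
Conditions: SeO2 (cat.), t-BuOOH, salicylic acid (cat.), CH2Cl2, rt; then MnO2, CH2Cl2, rt
Reagents that add atoms: tert-butyl hydroperoxide CC(C)(C)OO (oxygen relayed by catalytic selenium dioxide O=[Se]=O)
Why: Riley allylic oxidation: the ene reaction and [2,3]-shift of SeO2 attack the more electron-rich terminal alkene at its E-methyl group, while the allylic acetate deactivates the other alkene; MnO2 then oxidises only the allylic alcohol, so the alcohol/aldehyde mixture converges on the E-enal.

Step 2
Reactants: 3 (2E,6E)-3,7-dimethyl-8-oxoocta-2,6-dien-1-yl acetate; 4 3-methylbut-3-en-2-one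
Product: 7 (2E,6E,8S)-8-hydroxy-3,7,11-trimethyl-10-oxododeca-2,6,11-trien-1-yl acetate, via enol diisopinocampheylborinate 5 (not isolated), via boron aldolate 6 (not isolated)
Conditions: 4, (+)-Ipc2BCl, Et3N, Et2O, 0 °C; then 3, −78 → −20 °C; H2O2, MeOH, pH 7 buffer, 0 °C
Reagents that add atoms: none
Why: Reagent-controlled boron aldol reaction of a methyl ketone: 4 can enolise only at its methyl group, and the cyclic transition state of the (+)-Ipc2B enolate (from (−)-alpha-pinene) should add to the Si face of the enal, setting C9 as S. The acetate is inert to the boron enolate, and buffered peroxide only cleaves the B–C and B–O bonds.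

Step 3
Reactants: 7 (2E,6E,8S)-8-hydroxy-3,7,11-trimethyl-10-oxododeca-2,6,11-trien-1-yl acetate
Product: 8 (2E,6E,8S)-8-[(tert-butyldimethylsilyl)oxy]-3,7,11-trimethyl-10-oxododeca-2,6,11-trien-1-yl acetate
Conditions: TBSOTf, 2,6-lutidine, CH2Cl2, −78 °C
Reagents that add atoms: tert-butyldimethylsilyl trifluoromethanesulfonate CC(C)(C)[Si](C)(C)OS(=O)(=O)C(F)(F)F
Why: Silylation of a beta-hydroxy ketone with a silyl triflate and a hindered pyridine at low temperature is faster than elimination or retro-aldol cleavage. The TBS ether should survive methanolysis, saponification, organozinc and ruthenium reagents and leave with fluoride at the end.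

Step 4
Reactants: 8 (2E,6E,8S)-8-[(tert-butyldimethylsilyl)oxy]-3,7,11-trimethyl-10-oxododeca-2,6,11-trien-1-yl acetate
Product: 9 (2E,6E,8S)-8-[(tert-butyldimethylsilyl)oxy]-10-hydroxy-3,7,11-trimethyldodeca-2,6,11-trien-1-yl acetate (both C10 epimers)
Conditions: NaBH4, CeCl3·7H2O, MeOH, −78 °C
Reagents that add atoms: none
Why: Luche reduction: CeCl3 directs borohydride to 1,2-addition at the enone and the cold medium spares the acetate. The new carbinol forms as both epimers, which is harmless because this centre is destroyed in the next step.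

Step 5
Reactants: 9 (2E,6E,8S)-8-[(tert-butyldimethylsilyl)oxy]-10-hydroxy-3,7,11-trimethyldodeca-2,6,11-trien-1-yl acetate; 10 trimethyl orthoacetate
Product: 12 methyl (4E,7S,8E,12E)-14-acetoxy-7-[(tert-butyldimethylsilyl)oxy]-4,8,12-trimethyltetradeca-4,8,12-trienoate, via mixed ketene acetal 11 (not isolated)
Conditions: MeC(OMe)3, EtCO2H (cat.), 120 °C, removal of MeOH
Reagents that add atoms: none
Why: Johnson–Claisen rearrangement: acid-catalysed exchange gives the mixed ketene acetal, and its chair transition state with the carbinol substituent equatorial should give the E-trisubstituted C11=C12 alkene, the C13–C14 bond and the ester whose carbonyl carbon is later lost as CO2.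

Step 6
Reactants: 12 methyl (4E,7S,8E,12E)-14-acetoxy-7-[(tert-butyldimethylsilyl)oxy]-4,8,12-trimethyltetradeca-4,8,12-trienoate
Product: 13 methyl (4E,7S,8E,12E)-7-[(tert-butyldimethylsilyl)oxy]-14-hydroxy-4,8,12-trimethyltetradeca-4,8,12-trienoate
Conditions: K2CO3 (cat.), MeOH, 0 °C → rt
Reagents that add atoms: none
Why: Transesterification: methoxide cleaves the primary allylic acetate, while exchange at the methyl ester is degenerate and the TBS ether is stable.

Step 7
Reactants: 13 methyl (4E,7S,8E,12E)-7-[(tert-butyldimethylsilyl)oxy]-14-hydroxy-4,8,12-trimethyltetradeca-4,8,12-trienoate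
Product: 14 methyl (4E,7S,8E,12E)-7-[(tert-butyldimethylsilyl)oxy]-4,8,12-trimethyl-14-oxotetradeca-4,8,12-trienoate
Conditions: MnO2, CH2Cl2, rt
Reagents that add atoms: none
Why: MnO2 oxidises allylic alcohols selectively to enals and leaves the silyl ether, the ester and the isolated alkenes untouched.

Step 8
Reactants: 14 methyl (4E,7S,8E,12E)-7-[(tert-butyldimethylsilyl)oxy]-4,8,12-trimethyl-14-oxotetradeca-4,8,12-trienoate
Product: 15 methyl (4E,7S,8E,12E,14R)-7-[(tert-butyldimethylsilyl)oxy]-14-hydroxy-4,8,12-trimethylhexadeca-4,8,12,15-tetraenoate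
Conditions: Zn(CH=CH2)2 (salt-free), (+)-3-exo-morpholinoisoborneol (10 mol %), toluene/hexane, −30 → 0 °C; aq. NH4Cl
Reagents that add atoms: divinylzinc C=C[Zn]C=C
Why: Amino-alcohol-catalysed enantioselective addition of a vinylzinc reagent to an aldehyde: the zinc aminoalkoxide should deliver the vinyl group to the Re face of the enal carbonyl, giving the 14R carbinol (this centre is C2 and becomes S in the lactone). Organozinc reagents add 1,2 to the enal and leave the methyl ester alone.

Step 9
Reactants: 15 methyl (4E,7S,8E,12E,14R)-7-[(tert-butyldimethylsilyl)oxy]-14-hydroxy-4,8,12-trimethylhexadeca-4,8,12,15-tetraenoate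
Product: 16 (4E,7S,8E,12E,14R)-7-[(tert-butyldimethylsilyl)oxy]-14-hydroxy-4,8,12-trimethylhexadeca-4,8,12,15-tetraenoic acid
Conditions: LiOH, THF/MeOH/H2O, 0 °C → rt; citric acid to pH 4
Reagents that add atoms: lithium hydroxide [Li+].[OH-]
Why: Saponification of an unhindered methyl ester; the doubly allylic carbinol and the TBS ether are stable to hydroxide, and the mild citric acid work-up avoids ionising the doubly allylic alcohol. It is placed here because no base can be used once the butenolide exists.

Step 10
Reactants: 16 (4E,7S,8E,12E,14R)-7-[(tert-butyldimethylsilyl)oxy]-14-hydroxy-4,8,12-trimethylhexadeca-4,8,12,15-tetraenoic acid; 17 N-hydroxyphthalimide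
Product: 18 1,3-dioxoisoindolin-2-yl (4E,7S,8E,12E,14R)-7-[(tert-butyldimethylsilyl)oxy]-14-hydroxy-4,8,12-trimethylhexadeca-4,8,12,15-tetraenoate
Conditions: N,N'-diisopropylcarbodiimide, CH2Cl2, 0 °C → rt
Reagents that add atoms: none
Why: Carbodiimide coupling: without an acyl-transfer catalyst the acidic N-hydroxyphthalimide captures the O-acylisourea much faster than the hindered secondary alcohol, so the redox-active ester should form chemoselectively.

Step 11
Reactants: 19 2-(bromomethyl)acrylic acid; 20 sodium benzenesulfinate
Product: 21 2-[(phenylsulfonyl)methyl]prop-2-enoic acid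
Conditions: PhSO2Na, MeOH, reflux
Reagents that add atoms: none
Why: Substitution of an allylic bromide by the soft sulfur nucleophile benzenesulfinate; direct and allylically transposed attack give the same product, and the carboxylic acid is too weak to protonate sulfinate.

Step 12
Reactants: 18 1,3-dioxoisoindolin-2-yl (4E,7S,8E,12E,14R)-7-[(tert-butyldimethylsilyl)oxy]-14-hydroxy-4,8,12-trimethylhexadeca-4,8,12,15-tetraenoate; 21 2-[(phenylsulfonyl)methyl]prop-2-enoic acid
Product: 22 1,3-dioxoisoindolin-2-yl (4E,7S,8E,12E,14R)-7-[(tert-butyldimethylsilyl)oxy]-4,8,12-trimethyl-14-({2-[(phenylsulfonyl)methyl]prop-2-enoyl}oxy)hexadeca-4,8,12,15-tetraenoate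
Conditions: N,N'-diisopropylcarbodiimide, 4-dimethylaminopyridine (5 mol %), CH2Cl2, −10 → 0 °C
Reagents that add atoms: none
Why: Steglich esterification of the secondary alcohol: the acylpyridinium ion of 21 is far more electrophilic than the N-acyloxyphthalimide, and addition of the pyridine catalyst to the allyl sulfone is degenerate because sulfinate returns.

Step 13
Reactants: 22 1,3-dioxoisoindolin-2-yl (4E,7S,8E,12E,14R)-7-[(tert-butyldimethylsilyl)oxy]-4,8,12-trimethyl-14-({2-[(phenylsulfonyl)methyl]prop-2-enoyl}oxy)hexadeca-4,8,12,15-tetraenoate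
Product: 23 1,3-dioxoisoindolin-2-yl (4E,7S,8E,12E)-7-[(tert-butyldimethylsilyl)oxy]-4,8,12-trimethyl-13-{(2S)-5-oxo-4-[(phenylsulfonyl)methyl]-2,5-dihydrofuran-2-yl}trideca-4,8,12-trienoate
Conditions: second-generation Grubbs catalyst RuCl2(=CHPh)(H2IMes)(PCy3) (10 mol %), CH2Cl2 (5 mM), 40 °C
Reagents that add atoms: none
Why: Ring-closing metathesis: the carbene should load on the only monosubstituted alkene and close the five-membered ring onto the acrylate with loss of ethylene. The trisubstituted alkenes are inert, and closure onto C7=C8 would require the E-C3=C4 alkene inside a seven-membered ring.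

Step 14
Reactants: 23 1,3-dioxoisoindolin-2-yl (4E,7S,8E,12E)-7-[(tert-butyldimethylsilyl)oxy]-4,8,12-trimethyl-13-{(2S)-5-oxo-4-[(phenylsulfonyl)methyl]-2,5-dihydrofuran-2-yl}trideca-4,8,12-trienoate
Product: 24 (3aR,6E,9S,10E,14E,15aS)-9-[(tert-butyldimethylsilyl)oxy]-6,10,14-trimethyl-3-methylidene-3a,4,5,8,9,12,13,15a-octahydrocyclotetradeca[b]furan-2(3H)-one
Conditions: Ru(bpy)3Cl2·6H2O (2 mol %), Hantzsch ester (1.5 equiv), degassed MeCN/CH2Cl2 (1:1, 1 mM), blue LEDs (450 nm), rt; aq. NaHCO3 wash
Reagents that add atoms: none
Why: Proposed new method: the excited divalent ruthenium complex is reductively quenched by Hantzsch ester, and the resulting monovalent ruthenium complex transfers an electron to the N-acyloxyphthalimide, which releases CO2, phthalimide anion and the nucleophilic primary C14 radical; this radical adds to the electron-poor beta-carbon C1 of the butenolide, the tertiary C15 radical expels PhSO2 by beta-scission to form C15=C17, and the sulfonyl radical is reduced to sulfinate, so the closest known reactions are the photoredox decarboxylative allylation of N-acyloxyphthalimides with 2-(sulfonylmethyl)acrylates and decarboxylative conjugate-addition macrocyclisation. The 14-membered carbocycle closes in a 14-exo-trig mode, since C15 stays outside the new ring. The new stereocentre C1 is controlled by C2: the radical should enter anti to the C2 alkenyl substituent, the face favoured sterically and torsionally in gamma-substituted butenolides, which gives the trans ring fusion. Ring closure must outrun hydrogen transfer from Hantzsch ester and intermolecular addition; the high dilution, the polarity match and the irreversible sulfonyl loss should secure this. The C11=C12 geometry must be retained, which rests on the slow 3-exo closure of the homoallylic radical onto the methyl-bearing C12 and its fast reopening. C2 must keep its configuration, which the base-free medium should secure. Benzenesulfinic acid is washed out with bicarbonate before concentration so that it cannot add back to the methylene lactone.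

Step 15
Reactants: 24 (3aR,6E,9S,10E,14E,15aS)-9-[(tert-butyldimethylsilyl)oxy]-6,10,14-trimethyl-3-methylidene-3a,4,5,8,9,12,13,15a-octahydrocyclotetradeca[b]furan-2(3H)-one
Product: 25 (3aR,6E,9S,10E,14E,15aS)-9-hydroxy-6,10,14-trimethyl-3-methylidene-3a,4,5,8,9,12,13,15a-octahydrocyclotetradeca[b]furan-2(3H)-one
Conditions: HF·pyridine, pyridine, THF, 0 °C → rt
Reagents that add atoms: none
Why: Fluoride cleavage of the silyl ether under buffered, weakly acidic conditions should leave the methylene lactone, the doubly allylic lactone C–O bond and the alkenes untouched; basic fluoride sources are avoided.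

Step 16
Reactants: 25 (3aR,6E,9S,10E,14E,15aS)-9-hydroxy-6,10,14-trimethyl-3-methylidene-3a,4,5,8,9,12,13,15a-octahydrocyclotetradeca[b]furan-2(3H)-one
Product: 26 (3aR,6E,9S,10E,14E,15aS)-6,10,14-trimethyl-3-methylidene-2-oxo-2,3,3a,4,5,8,9,12,13,15a-decahydrocyclotetradeca[b]furan-9-yl acetate
Conditions: Ac2O, pyridine, 4-dimethylaminopyridine (cat.), CH2Cl2, 0 °C
Reagents that add atoms: acetic anhydride CC(=O)OC(C)=O
Why: Acyl-transfer catalysis acetylates the secondary allylic alcohol with retention at C9; addition of the pyridine bases to the methylene lactone is reversible and no strong base is present.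

## Compound list

1 | geranyl acetate, (2E)-3,7-dimethylocta-2,6-dien-1-yl acetate | CC(C)=CCC/C(C)=C/COC(C)=O | starting material
2 | (2E,6E)-8-hydroxy-3,7-dimethylocta-2,6-dien-1-yl acetate (8-hydroxygeranyl acetate) | OC/C(C)=C/CC/C(C)=C/COC(C)=O | intermediate (not isolated)
3 | (2E,6E)-3,7-dimethyl-8-oxoocta-2,6-dien-1-yl acetate | O=C/C(C)=C/CC/C(C)=C/COC(C)=O | intermediate
4 | 3-methylbut-3-en-2-one | CC(=O)C(C)=C | starting material
5 | 3-methylbuta-1,3-dien-2-yl diisopinocampheylborinate (both isopinocampheyl groups from (−)-alpha-pinene) | C=C(OB([C@H]1C[C@H]2C[C@@H]([C@@H]1C)C2(C)C)[C@H]1C[C@H]2C[C@@H]([C@@H]1C)C2(C)C)C(C)=C | intermediate (not isolated)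
6 | boron aldolate, the O-diisopinocampheylboryl derivative of 7 (8S) | C=C(C)C(=O)C[C@H](OB([C@H]1C[C@H]2C[C@@H]([C@@H]1C)C2(C)C)[C@H]1C[C@H]2C[C@@H]([C@@H]1C)C2(C)C)/C(C)=C/CC/C(C)=C/COC(C)=O | intermediate (not isolated)
7 | (2E,6E,8S)-8-hydroxy-3,7,11-trimethyl-10-oxododeca-2,6,11-trien-1-yl acetate | C=C(C)C(=O)C[C@H](O)/C(C)=C/CC/C(C)=C/COC(C)=O | intermediate
8 | (2E,6E,8S)-8-[(tert-butyldimethylsilyl)oxy]-3,7,11-trimethyl-10-oxododeca-2,6,11-trien-1-yl acetate | C=C(C)C(=O)C[C@H](O[Si](C)(C)C(C)(C)C)/C(C)=C/CC/C(C)=C/COC(C)=O | intermediate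
9 | (2E,6E,8S)-8-[(tert-butyldimethylsilyl)oxy]-10-hydroxy-3,7,11-trimethyldodeca-2,6,11-trien-1-yl acetate, both C10 epimers | C=C(C)C(O)C[C@H](O[Si](C)(C)C(C)(C)C)/C(C)=C/CC/C(C)=C/COC(C)=O | intermediate
10 | trimethyl orthoacetate | COC(C)(OC)OC | starting material
11 | (2E,6E,8S)-8-[(tert-butyldimethylsilyl)oxy]-10-[(1-methoxyethenyl)oxy]-3,7,11-trimethyldodeca-2,6,11-trien-1-yl acetate (mixed ketene acetal, both C10 epimers) | C=C(OC)OC(C(C)=C)C[C@H](O[Si](C)(C)C(C)(C)C)/C(C)=C/CC/C(C)=C/COC(C)=O | intermediate (not isolated)
12 | methyl (4E,7S,8E,12E)-14-acetoxy-7-[(tert-butyldimethylsilyl)oxy]-4,8,12-trimethyltetradeca-4,8,12-trienoate | COC(=O)CC/C(C)=C/C[C@H](O[Si](C)(C)C(C)(C)C)/C(C)=C/CC/C(C)=C/COC(C)=O | intermediate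
13 | methyl (4E,7S,8E,12E)-7-[(tert-butyldimethylsilyl)oxy]-14-hydroxy-4,8,12-trimethyltetradeca-4,8,12-trienoate | COC(=O)CC/C(C)=C/C[C@H](O[Si](C)(C)C(C)(C)C)/C(C)=C/CC/C(C)=C/CO | intermediate
14 | methyl (4E,7S,8E,12E)-7-[(tert-butyldimethylsilyl)oxy]-4,8,12-trimethyl-14-oxotetradeca-4,8,12-trienoate | COC(=O)CC/C(C)=C/C[C@H](O[Si](C)(C)C(C)(C)C)/C(C)=C/CC/C(C)=C/C=O | intermediate
15 | methyl (4E,7S,8E,12E,14R)-7-[(tert-butyldimethylsilyl)oxy]-14-hydroxy-4,8,12-trimethylhexadeca-4,8,12,15-tetraenoate | COC(=O)CC/C(C)=C/C[C@H](O[Si](C)(C)C(C)(C)C)/C(C)=C/CC/C(C)=C/[C@H](O)C=C | intermediate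
16 | (4E,7S,8E,12E,14R)-7-[(tert-butyldimethylsilyl)oxy]-14-hydroxy-4,8,12-trimethylhexadeca-4,8,12,15-tetraenoic acid | OC(=O)CC/C(C)=C/C[C@H](O[Si](C)(C)C(C)(C)C)/C(C)=C/CC/C(C)=C/[C@H](O)C=C | intermediate
17 | N-hydroxyphthalimide | ON1C(=O)c2ccccc2C1=O | starting material
18 | 1,3-dioxoisoindolin-2-yl (4E,7S,8E,12E,14R)-7-[(tert-butyldimethylsilyl)oxy]-14-hydroxy-4,8,12-trimethylhexadeca-4,8,12,15-tetraenoate | O=C(ON1C(=O)c2ccccc2C1=O)CC/C(C)=C/C[C@H](O[Si](C)(C)C(C)(C)C)/C(C)=C/CC/C(C)=C/[C@H](O)C=C | intermediate
19 | 2-(bromomethyl)acrylic acid | OC(=O)C(=C)CBr | starting material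
20 | sodium benzenesulfinate | [Na+].[O-]S(=O)c1ccccc1 | starting material
21 | 2-[(phenylsulfonyl)methyl]prop-2-enoic acid | C=C(CS(=O)(=O)c1ccccc1)C(=O)O | intermediate
22 | 1,3-dioxoisoindolin-2-yl (4E,7S,8E,12E,14R)-7-[(tert-butyldimethylsilyl)oxy]-4,8,12-trimethyl-14-({2-[(phenylsulfonyl)methyl]prop-2-enoyl}oxy)hexadeca-4,8,12,15-tetraenoate | O=C(ON1C(=O)c2ccccc2C1=O)CC/C(C)=C/C[C@H](O[Si](C)(C)C(C)(C)C)/C(C)=C/CC/C(C)=C/[C@H](OC(=O)C(=C)CS(=O)(=O)c1ccccc1)C=C | intermediate
23 | 1,3-dioxoisoindolin-2-yl (4E,7S,8E,12E)-7-[(tert-butyldimethylsilyl)oxy]-4,8,12-trimethyl-13-{(2S)-5-oxo-4-[(phenylsulfonyl)methyl]-2,5-dihydrofuran-2-yl}trideca-4,8,12-trienoate | O=C(ON1C(=O)c2ccccc2C1=O)CC/C(C)=C/C[C@H](O[Si](C)(C)C(C)(C)C)/C(C)=C/CC/C(C)=C/[C@@H]1OC(=O)C(CS(=O)(=O)c2ccccc2)=C1 | intermediate (key-step precursor)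
24 | (3aR,6E,9S,10E,14E,15aS)-9-[(tert-butyldimethylsilyl)oxy]-6,10,14-trimethyl-3-methylidene-3a,4,5,8,9,12,13,15a-octahydrocyclotetradeca[b]furan-2(3H)-one | C=C1C(=O)O[C@H]2/C=C(\C)CC/C=C(\C)[C@@H](O[Si](C)(C)C(C)(C)C)C/C=C(\C)CC[C@H]12 | intermediate (key-step product)
25 | (3aR,6E,9S,10E,14E,15aS)-9-hydroxy-6,10,14-trimethyl-3-methylidene-3a,4,5,8,9,12,13,15a-octahydrocyclotetradeca[b]furan-2(3H)-one | C=C1C(=O)O[C@H]2/C=C(\C)CC/C=C(\C)[C@@H](O)C/C=C(\C)CC[C@H]12 | intermediate
26 | (3aR,6E,9S,10E,14E,15aS)-6,10,14-trimethyl-3-methylidene-2-oxo-2,3,3a,4,5,8,9,12,13,15a-decahydrocyclotetradeca[b]furan-9-yl acetate (CNP0129197.2) | C=C1C(=O)O[C@H]2/C=C(\C)CC/C=C(\C)[C@@H](OC(C)=O)C/C=C(\C)CC[C@H]12 | target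

## Step count and least certain steps

Total: 16 steps. Longest linear sequence: 15 steps from geranyl acetate (steps 1–10 and 12–16); step 11 is a one-step side branch.

**Step 14 (key step, proposed new method).**
- Most likely failure: the C14 radical is quenched by hydrogen transfer from Hantzsch ester, or adds intermolecularly, before the 14-membered ring closes. Further losses are specific to the sulfonylmethyl butenolide: sulfinate adding back to the product, sulfonyl radicals isomerising the trisubstituted alkenes, and erosion of the anti facial preference at C1 by the tether. Slow closure would also give the homoallylic radical time to scramble the C11=C12 geometry.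
- Fallback (known chemistry; ring closure and methylene formation separated): it sets out from 18 and returns at 24. Esterification of 18 with acrylic acid (carbodiimide, catalytic 4-dimethylaminopyridine) would give the acrylate F1. Ring-closing metathesis with the same ruthenium catalyst would give the alpha-unsubstituted butenolide F2. Reductive decarboxylative Giese-type macrocyclisation (Ru(bpy)3Cl2, Hantzsch ester, blue light, high dilution) would give the saturated trans-fused lactone F3. Aminomethylation of its lithium enolate (LiN(iPr)2, THF, −78 °C, then dimethylmethylideneammonium iodide) would give the Mannich base F4. N-Methylation with MeI and elimination with NaHCO3 would give 24.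

**Step 13 (and the passage of the redox-active ester through steps 12 and 13).**
- Most likely failure: the N-acyloxyphthalimide is lost by acyl transfer to the C2 hydroxyl during the catalysed esterification or is degraded at the ruthenium carbene. Closure onto the hindered, electron-poor 1,1-disubstituted acrylate may also be slow enough for ionisation or allylic transposition of the doubly allylic ester to compete.
- Fallback (activated ester installed last): it sets out from 15 and returns at 23. Esterification of 15 with 21 would give the diene methyl ester F5. Ring-closing metathesis would give the butenolide methyl ester F6. Non-basic cleavage of the methyl ester with Me3SnOH (1,2-dichloroethane, 60 °C) would give the butenolide acid F7. Carbodiimide coupling with 17 would give 23.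

**Step 8.**
- Most likely failure: insufficient facial selectivity in the vinyl transfer to a beta,beta-disubstituted enal, or an uncatalysed racemic background reaction caused by residual magnesium salts in the divinylzinc.
- Fallback (alkynylation followed by semireduction): it sets out from 14 and returns at 15. Zinc/ProPhenol-catalysed addition of trimethylsilylacetylene (Me2Zn, the ProPhenol antipode that adds to the Re face) would give the silylated propargylic alcohol F8. K2CO3 in MeOH would give the terminal alkyne F9. Semihydrogenation over Pd/CaCO3 poisoned with Pb(OAc)2 and quinoline would give 15.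

**Step 2.**
- Most likely failure: only moderate enantioselectivity, which is typical of methyl ketone enolborinates. The minor enantiomer would later give remote diastereomers that are hard to separate.

## Further compounds

F1 | step 14 | 1,3-dioxoisoindolin-2-yl (4E,7S,8E,12E,14R)-14-(acryloyloxy)-7-[(tert-butyldimethylsilyl)oxy]-4,8,12-trimethylhexadeca-4,8,12,15-tetraenoate | O=C(ON1C(=O)c2ccccc2C1=O)CC/C(C)=C/C[C@H](O[Si](C)(C)C(C)(C)C)/C(C)=C/CC/C(C)=C/[C@H](OC(=O)C=C)C=C
F2 | step 14 | 1,3-dioxoisoindolin-2-yl (4E,7S,8E,12E)-7-[(tert-butyldimethylsilyl)oxy]-4,8,12-trimethyl-13-[(2R)-5-oxo-2,5-dihydrofuran-2-yl]trideca-4,8,12-trienoate | O=C(ON1C(=O)c2ccccc2C1=O)CC/C(C)=C/C[C@H](O[Si](C)(C)C(C)(C)C)/C(C)=C/CC/C(C)=C/[C@@H]1OC(=O)C=C1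
F3 | step 14 | (3aR,6E,9S,10E,14E,15aR)-9-[(tert-butyldimethylsilyl)oxy]-6,10,14-trimethyl-3a,4,5,8,9,12,13,15a-octahydrocyclotetradeca[b]furan-2(3H)-one | C1C(=O)O[C@H]2/C=C(\C)CC/C=C(\C)[C@@H](O[Si](C)(C)C(C)(C)C)C/C=C(\C)CC[C@H]12
F4 | step 14 | (3aR,6E,9S,10E,14E,15aR)-9-[(tert-butyldimethylsilyl)oxy]-3-[(dimethylamino)methyl]-6,10,14-trimethyl-3a,4,5,8,9,12,13,15a-octahydrocyclotetradeca[b]furan-2(3H)-one (C3 epimers) | CN(C)CC1C(=O)O[C@H]2/C=C(\C)CC/C=C(\C)[C@@H](O[Si](C)(C)C(C)(C)C)C/C=C(\C)CC[C@H]12
F5 | step 13 | methyl (4E,7S,8E,12E,14R)-7-[(tert-butyldimethylsilyl)oxy]-4,8,12-trimethyl-14-({2-[(phenylsulfonyl)methyl]prop-2-enoyl}oxy)hexadeca-4,8,12,15-tetraenoate | COC(=O)CC/C(C)=C/C[C@H](O[Si](C)(C)C(C)(C)C)/C(C)=C/CC/C(C)=C/[C@H](OC(=O)C(=C)CS(=O)(=O)c1ccccc1)C=C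
F6 | step 13 | methyl (4E,7S,8E,12E)-7-[(tert-butyldimethylsilyl)oxy]-4,8,12-trimethyl-13-{(2S)-5-oxo-4-[(phenylsulfonyl)methyl]-2,5-dihydrofuran-2-yl}trideca-4,8,12-trienoate | COC(=O)CC/C(C)=C/C[C@H](O[Si](C)(C)C(C)(C)C)/C(C)=C/CC/C(C)=C/[C@@H]1OC(=O)C(CS(=O)(=O)c2ccccc2)=C1
F7 | step 13 | (4E,7S,8E,12E)-7-[(tert-butyldimethylsilyl)oxy]-4,8,12-trimethyl-13-{(2S)-5-oxo-4-[(phenylsulfonyl)methyl]-2,5-dihydrofuran-2-yl}trideca-4,8,12-trienoic acid | OC(=O)CC/C(C)=C/C[C@H](O[Si](C)(C)C(C)(C)C)/C(C)=C/CC/C(C)=C/[C@@H]1OC(=O)C(CS(=O)(=O)c2ccccc2)=C1
F8 | step 8 | methyl (4E,7S,8E,12E,14S)-7-[(tert-butyldimethylsilyl)oxy]-14-hydroxy-4,8,12-trimethyl-16-(trimethylsilyl)hexadeca-4,8,12-trien-15-ynoate | COC(=O)CC/C(C)=C/C[C@H](O[Si](C)(C)C(C)(C)C)/C(C)=C/CC/C(C)=C/[C@H](O)C#C[Si](C)(C)C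
F9 | step 8 | methyl (4E,7S,8E,12E,14S)-7-[(tert-butyldimethylsilyl)oxy]-14-hydroxy-4,8,12-trimethylhexadeca-4,8,12-trien-15-ynoate | COC(=O)CC/C(C)=C/C[C@H](O[Si](C)(C)C(C)(C)C)/C(C)=C/CC/C(C)=C/[C@H](O)C#C
A1 | alternative 1 | 14-membered cyclic silyl ether (C9–O–SiMe2–C12) with an allyl group on C9, a methylidene on C12 and the saturated trans-fused lactone | C=CC[C@@H]1O[Si](C)(C)C(=C)CC[C@@H]2CC(=O)O[C@H]2/C=C(\C)CC/C=C1\C
A2 | alternative 1 | 14-membered carbocycle strapped C9–O–SiMe2–C12 (cyclic alkenylsiloxane) with saturated lactone | C[Si]1(C)O[C@H]2C/C=C1/CC[C@@H]1CC(=O)O[C@H]1/C=C(\C)CC/C=C2\C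
A3 | alternative 2 | seco diyne with methyl-capped alkynes at C3 and C4, free C2 hydroxyl, C9 TBS ether and a C15 methylidene bearing a p-methoxybenzyl ether | CC#C[C@H](O)[C@H](CC/C(C)=C/C[C@H](O[Si](C)(C)C(C)(C)C)/C(C)=C/CCC#CC)C(=C)COCc1ccc(OC)cc1
A4 | alternative 2 | 14-membered cycloalkynol (C3≡C4) | O[C@H]1C#CCC/C=C(\C)[C@@H](O[Si](C)(C)C(C)(C)C)C/C=C(\C)CC[C@@H]1C(=C)COCc1ccc(OC)cc1
A5 | alternative 3 | seco ynal: trans-disubstituted saturated lactone with a C9 aldehyde and a methyl-capped C7≡C8 alkyne | C1C(=O)O[C@@H](/C=C(\C)CCC#CC)[C@@H]1CC/C(C)=C/CC=O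
A6 | alternative 3 | macrocyclic C9 triethylsilyl ether with saturated lactone | C1C(=O)O[C@H]2/C=C(\C)CC/C=C(\C)[C@@H](O[Si](CC)(CC)CC)C/C=C(\C)CC[C@H]12
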